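**Retrosynthetic overview**

1. The C3–OH of the flavonol comes from C3–Bpin, and that from C3–I (steps 6 and 7).
2. Ring C (the pyranone) comes from ynone 9 and ICl: O1–C2 and C3–I form while one O-methyl group is lost (step 5).
3. The feature the route rests on is ring A: in 9 it is a 2,4,6-trimethoxy-3,5-dimethylphenyl ketone with a mirror plane, so either ortho methoxy oxygen can become O1 and both give C5-OMe, C6-Me, C7-OMe, C8-Me, while C3 (alpha to C4=O) takes the iodine that is later exchanged for OH.
4. Ynone 9 comes from aldehyde 5 and alkyne 6 (acetylide addition, then MnO2); aldehyde 5 comes from 2,4,6-trimethoxytoluene 1 by ortho-lithiation/methylation and Vilsmeier formylation.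
5. Ring order: rings A and B are bought intact; ring C is the only ring formed.

Key step: step 5

Remark: the target has no stereocentre; carbinol 8 is formed as a racemate and its stereocentre is removed by the oxidation in step 4.

**Step 1**
Reactants: 1 2,4,6-trimethoxytoluene
Product: 3 1,3,5-trimethoxy-2,4-dimethylbenzene, via aryllithium 2 (not isolated)
Conditions: n-BuLi (1.2 equiv), TMEDA, THF, 0 °C → rt; then MeI, −78 °C → rt
Reagents that add atoms: iodomethane, CI
Why: Directed ortho-metalation removes the ring hydrogen flanked by two methoxy groups (the two such positions of 1 are equivalent), and the aryllithium is methylated by SN2 attack on iodomethane.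

**Step 2**
Reactants: 3 1,3,5-trimethoxy-2,4-dimethylbenzene
Product: 5 2,4,6-trimethoxy-3,5-dimethylbenzaldehyde, via iminium salt 4 (not isolated)
Conditions: POCl3, DMF, 0 °C → 70 °C; then ice-water, rt
Reagents that add atoms: N,N-dimethylformamide, CN(C)C=O; water, O
Why: Vilsmeier–Haack formylation attacks the only free ring position, which is ortho, ortho and para to the three methoxy groups, and hydrolysis of the iminium salt releases the aldehyde.

**Step 3**
Reactants: 5 2,4,6-trimethoxy-3,5-dimethylbenzaldehyde; 6 1-ethynyl-2-methoxybenzene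
Product: 8 rac-3-(2-methoxyphenyl)-1-(2,4,6-trimethoxy-3,5-dimethylphenyl)prop-2-yn-1-ol, via lithium acetylide 7 (not isolated)
Conditions: 6, n-BuLi, THF, −78 °C; then 5, −78 °C → 0 °C; H2O quench
Reagents that add atoms: none
Why: 1,2-Addition of a lithium acetylide to a non-enolisable aromatic aldehyde; the carbinol centre forms as a racemate, which does not matter because it is oxidised in step 4, and the neutral quench protects the acid-labile electron-rich carbinol.

**Step 4**
Reactants: 8 rac-3-(2-methoxyphenyl)-1-(2,4,6-trimethoxy-3,5-dimethylphenyl)prop-2-yn-1-ol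
Product: 9 3-(2-methoxyphenyl)-1-(2,4,6-trimethoxy-3,5-dimethylphenyl)prop-2-yn-1-one
Conditions: activated MnO2 (excess), CH2Cl2, rt
Reagents that add atoms: none
Why: MnO2 oxidation of a secondary alcohol that is both benzylic and propargylic runs under neutral conditions, which spare the alkyne and the aryl methyl ethers.

**Step 5**
Reactants: 9 3-(2-methoxyphenyl)-1-(2,4,6-trimethoxy-3,5-dimethylphenyl)prop-2-yn-1-one; 10 iodine monochloride
Product: 12 3-iodo-5,7-dimethoxy-2-(2-methoxyphenyl)-6,8-dimethyl-4H-chromen-4-one, via O-methyl oxonium chloride 11 (not isolated)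
Conditions: ICl (1.2 equiv, 1 M in CH2Cl2), CH2Cl2, −78 °C → 0 °C; then aq. Na2S2O3
Reagents that add atoms: iodine monochloride, ClI
Why: ICl activates the alkyne of 9 as an iodonium species; the ketone makes the neighbouring alkyne carbon electron-poor and the 2-methoxyphenyl group stabilises positive charge at the other, so iodine bonds to the carbon alpha to the carbonyl and an ortho methoxy oxygen of ring A attacks the aryl-bearing carbon, forming O1–C2 and C3–I in oxonium chloride 11. Chloride then removes the O-methyl group by SN2 attack, chloromethane leaves and neutral 3-iodochromone 12 remains. The closest known reaction is the ICl-induced cyclisation of ortho-methoxyaryl alkynyl ketones to 3-iodochromones. Ring C closes in the 6-endo-dig mode and no stereocentre is formed. The step needs closure by a ring A oxygen and not 5-endo closure by the ring B methoxy oxygen (a benzofuran) or 5-exo closure to an aurone; both alternatives would put the nucleophile alpha and iodine beta to the ketone, against the polarisation of the ynone, and the mirror symmetry of ring A means only one chromone can form. Nuclear iodination is held back because ring A has no free position and ring B is less activated than the alkyne at −78 °C with only a small excess of ICl.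

**Step 6**
Reactants: 12 3-iodo-5,7-dimethoxy-2-(2-methoxyphenyl)-6,8-dimethyl-4H-chromen-4-one
Product: 13 5,7-dimethoxy-2-(2-methoxyphenyl)-6,8-dimethyl-3-(4,4,5,5-tetramethyl-1,3,2-dioxaborolan-2-yl)-4H-chromen-4-one
Conditions: PdCl2(dppf) (5 mol %), B2pin2 (1.5 equiv), KOAc (3 equiv), 1,4-dioxane, 90 °C, argon; short silica plug
Reagents that add atoms: bis(pinacolato)diboron, CC1(C)OB(OC1(C)C)B1OC(C)(C)C(C)(C)O1
Why: Miyaura borylation: zerovalent palladium inserts into the C3–I bond, acetate-assisted transmetalation with B2pin2 and reductive elimination form the C3–B bond, and the weak base KOAc leaves the base-sensitive pyranone ring closed and disfavours Suzuki homocoupling.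

**Step 7**
Reactants: 13 5,7-dimethoxy-2-(2-methoxyphenyl)-6,8-dimethyl-3-(4,4,5,5-tetramethyl-1,3,2-dioxaborolan-2-yl)-4H-chromen-4-one
Product: 14 3-hydroxy-5,7-dimethoxy-2-(2-methoxyphenyl)-6,8-dimethyl-4H-chromen-4-one
Conditions: 30% aq. H2O2, NaHCO3, THF/H2O, 0 °C → rt; then aq. Na2S2O3
Reagents that add atoms: hydrogen peroxide, OO
Why: Oxidation of a carbon–boron bond: hydroperoxide adds to boron, C3 migrates from boron to oxygen and hydrolysis of the borate gives the C3 enol, which is the flavonol; bicarbonate buffering keeps hydroperoxide from epoxidising or opening the chromone.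

**Compound list**

1 | 2,4,6-trimethoxytoluene | COc1cc(OC)c(C)c(OC)c1 | starting material
2 | (2,4,6-trimethoxy-3-methylphenyl)lithium | [Li]c1c(OC)c(C)c(OC)cc1OC | intermediate (not isolated)
3 | 1,3,5-trimethoxy-2,4-dimethylbenzene | COc1cc(OC)c(C)c(OC)c1C | intermediate
4 | N-methyl-N-[(2,4,6-trimethoxy-3,5-dimethylphenyl)methylidene]methanaminium dichlorophosphate | C[N+](C)=Cc1c(OC)c(C)c(OC)c(C)c1OC.[O-]P(=O)(Cl)Cl | intermediate (not isolated)
5 | 2,4,6-trimethoxy-3,5-dimethylbenzaldehyde | O=Cc1c(OC)c(C)c(OC)c(C)c1OC | intermediate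
6 | 1-ethynyl-2-methoxybenzene | C#Cc1ccccc1OC | starting material
7 | lithium (2-methoxyphenyl)acetylide | [Li]C#Cc1ccccc1OC | intermediate (not isolated)
8 | rac-3-(2-methoxyphenyl)-1-(2,4,6-trimethoxy-3,5-dimethylphenyl)prop-2-yn-1-ol (racemate) | COc1ccccc1C#CC(O)c1c(OC)c(C)c(OC)c(C)c1OC | intermediate
9 | 3-(2-methoxyphenyl)-1-(2,4,6-trimethoxy-3,5-dimethylphenyl)prop-2-yn-1-one | COc1ccccc1C#CC(=O)c1c(OC)c(C)c(OC)c(C)c1OC | intermediate
10 | iodine monochloride | ClI | starting material
11 | 3-iodo-5,7-dimethoxy-2-(2-methoxyphenyl)-1,6,8-trimethyl-4-oxo-4H-chromen-1-ium chloride | C[O+]1C(c2ccccc2OC)=C(I)C(=O)c2c(OC)c(C)c(OC)c(C)c21.[Cl-] | intermediate (not isolated)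
12 | 3-iodo-5,7-dimethoxy-2-(2-methoxyphenyl)-6,8-dimethyl-4H-chromen-4-one | COc1ccccc1-c1oc2c(C)c(OC)c(C)c(OC)c2c(=O)c1I | intermediate
13 | 5,7-dimethoxy-2-(2-methoxyphenyl)-6,8-dimethyl-3-(4,4,5,5-tetramethyl-1,3,2-dioxaborolan-2-yl)-4H-chromen-4-one | COc1ccccc1-c1oc2c(C)c(OC)c(C)c(OC)c2c(=O)c1B1OC(C)(C)C(C)(C)O1 | intermediate
14 | 3-hydroxy-5,7-dimethoxy-2-(2-methoxyphenyl)-6,8-dimethyl-4H-chromen-4-one | COc1ccccc1-c1oc2c(C)c(OC)c(C)c(OC)c2c(=O)c1O | target

**Step count**

Total steps: 7. Longest linear sequence: 7 steps (1 → 14); alkyne 6 and ICl 10 enter as bought compounds.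

**Steps most likely to fail**

1. Step 5 (key step). What may go wrong: electrophilic iodination of the anisole ring B competes with alkyne activation, or the reaction stops at the ICl adduct of the alkyne without demethylative closure. The fallback sets out from ynone 9 and comes back at target 14, replacing steps 5 to 7. BCl3 (1.1 equiv) in CH2Cl2 at −78 °C → 0 °C should cleave one of the two equivalent ortho methyl ethers through the boron chelate with the ketone and give 1-(2-hydroxy-4,6-dimethoxy-3,5-dimethylphenyl)-3-(2-methoxyphenyl)prop-2-yn-1-one F1. Catalytic DMAP in DMF at rt should close this phenol by 6-endo oxa-Michael addition to 5,7-dimethoxy-2-(2-methoxyphenyl)-6,8-dimethyl-4H-chromen-4-one F2. LDA in THF at −78 °C should deprotonate C3 to 3-lithio-5,7-dimethoxy-2-(2-methoxyphenyl)-6,8-dimethyl-4H-chromen-4-one F3, and B(OMe)3 should trap it as dimethyl [5,7-dimethoxy-2-(2-methoxyphenyl)-6,8-dimethyl-4-oxo-4H-chromen-3-yl]boronate F4. Oxidation in the same flask with H2O2/AcOH should then give 14.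

2. Step 6. What may go wrong: reductive loss of iodine (protodehalogenation) and slow transmetalation at the crowded C3, or protodeboronation during isolation. The fallback sets out from iodide 12 and comes back at boronate 13. Iodine–magnesium exchange with iPrMgCl·LiCl in THF at −40 °C should give chloro[5,7-dimethoxy-2-(2-methoxyphenyl)-6,8-dimethyl-4-oxo-4H-chromen-3-yl]magnesium F5. This is kept cold to prevent ring opening by beta-elimination and is quenched at that temperature with 2-isopropoxy-4,4,5,5-tetramethyl-1,3,2-dioxaborolane to give 13, which goes on to step 7.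

3. Step 1. What may go wrong: incomplete lithiation, or lithiation at the benzylic methyl group, leading to arene mixtures that are hard to separate. The fallback sets out from 1 and comes back at 3. Vilsmeier formylation (POCl3, DMF, 0 °C → 60 °C; then water) should give 2,4,6-trimethoxy-3-methylbenzaldehyde F6. Wolff–Kishner reduction in the Huang-Minlon manner (N2H4·H2O, KOH, diethylene glycol, 130 °C then 200 °C) should pass through (E)-[(2,4,6-trimethoxy-3-methylphenyl)methylidene]hydrazine F7 and give 3 with loss of nitrogen.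

**Further compounds**

F1 | step 5 | 1-(2-hydroxy-4,6-dimethoxy-3,5-dimethylphenyl)-3-(2-methoxyphenyl)prop-2-yn-1-one | COc1ccccc1C#CC(=O)c1c(O)c(C)c(OC)c(C)c1OC
F2 | step 5 | 5,7-dimethoxy-2-(2-methoxyphenyl)-6,8-dimethyl-4H-chromen-4-one | COc1ccccc1-c1cc(=O)c2c(OC)c(C)c(OC)c(C)c2o1
F3 | step 5 | 3-lithio-5,7-dimethoxy-2-(2-methoxyphenyl)-6,8-dimethyl-4H-chromen-4-one | COc1ccccc1-c1oc2c(C)c(OC)c(C)c(OC)c2c(=O)c1[Li]
F4 | step 5 | dimethyl [5,7-dimethoxy-2-(2-methoxyphenyl)-6,8-dimethyl-4-oxo-4H-chromen-3-yl]boronate | COc1ccccc1-c1oc2c(C)c(OC)c(C)c(OC)c2c(=O)c1B(OC)OC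
F5 | step 6 | chloro[5,7-dimethoxy-2-(2-methoxyphenyl)-6,8-dimethyl-4-oxo-4H-chromen-3-yl]magnesium | COc1ccccc1-c1oc2c(C)c(OC)c(C)c(OC)c2c(=O)c1[Mg]Cl
F6 | step 1 | 2,4,6-trimethoxy-3-methylbenzaldehyde | O=Cc1c(OC)cc(OC)c(C)c1OC
F7 | step 1 | (E)-[(2,4,6-trimethoxy-3-methylphenyl)methylidene]hydrazine | N/N=C/c1c(OC)cc(OC)c(C)c1OC
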